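**Plan**
- Retrosynthesis: the two phenol protecting groups and the ring acetyl group (C–C bond to the ring CH2) come off first. The trione ring is then cut at the two ring bonds on either side of the C(CH3)2(C=O)2 unit, one to the carbon bearing ArCH2 and one to the ring CH2.
- Enabling feature: the non-aromatic ring is a cyclohexane-1,3,5-trione. Its C(CH3)2 carbon and the two flanking carbonyl carbons are a dimethylmalonyl piece; the other three ring carbons (C–CH2Ar, C=O, CH2) are C3, C2 and C1 of a 4-arylbutan-2-one.
- Forward: the aromatic ring is bought complete, formylated, O-benzylated and extended by Wittig olefination to an enone. A 1,4-hydrosilylation then gives the regiodefined silyl enol ether.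
- The only ring made, the trione, closes by 3+3 annulation with dimethylmalonyl dichloride. C-acetylation at the ring CH2 and hydrogenolysis finish the route.
- Stereochemistry: the target has no stereocentre. The Z geometry of the enol ether is consumed in the annulation.

Key step: step 5

Remark: the target and the trione intermediates are written as one of several rapidly interconverting enol tautomers; this is a drawing choice, not a structural claim.

**Step 1**
Reactants: 1 2,6-dihydroxy-4-methoxyacetophenone
Product: 3 3-acetyl-2,4-dihydroxy-6-methoxybenzaldehyde, via iminium chloride 2 (not isolated)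
Conditions: POCl3 (1.2 equiv), DMF (3 equiv), EtOAc, 0 °C → rt; then H2O, 50 °C
Reagents that add atoms: N,N-dimethylformamide, CN(C)C=O; water, O
Why: Vilsmeier–Haack formylation, in which the chloroiminium ion attacks one of the two equivalent CH positions of the strongly activated ring, the iminium salt 2 deactivates the ring against a second attack, and warm water hydrolyses 2 to the aldehyde.

**Step 2**
Reactants: 3 3-acetyl-2,4-dihydroxy-6-methoxybenzaldehyde
Product: 4 3-acetyl-2,4-bis(benzyloxy)-6-methoxybenzaldehyde
Conditions: BnBr (2.5 equiv), K2CO3 (4 equiv), DMF, 60 °C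
Reagents that add atoms: benzyl bromide, BrCc1ccccc1
Why: Williamson ether synthesis, in which K2CO3 in warm DMF deprotonates both carbonyl-chelated phenols for O-benzylation while staying too mild for aldol condensation between the acetyl and formyl groups.

**Step 3**
Reactants: 4 3-acetyl-2,4-bis(benzyloxy)-6-methoxybenzaldehyde; 5 1-(triphenylphosphoranylidene)propan-2-one
Product: 6 (E)-4-[3-acetyl-2,4-bis(benzyloxy)-6-methoxyphenyl]but-3-en-2-one
Conditions: toluene, 100 °C
Reagents that add atoms: none
Why: Wittig olefination with a ketone-stabilised ylide, which should react only with the aldehyde (the aryl methyl ketone flanked by two benzyloxy groups is inert to it) and give the E enone as is usual for stabilised ylides.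

**Step 4**
Reactants: 6 (E)-4-[3-acetyl-2,4-bis(benzyloxy)-6-methoxyphenyl]but-3-en-2-one
Product: 7 (Z)-1-[2,6-bis(benzyloxy)-4-methoxy-3-[3-(triethylsilyloxy)but-2-en-1-yl]phenyl]ethan-1-one, the triethylsilyl enol ether ArCH2–CH=C(CH3)–OSiEt3
Conditions: Et3SiH (1.2 equiv), RhCl(PPh3)3 (1 mol %), toluene, 50 °C; filtration through Florisil, used directly
Reagents that add atoms: triethylsilane, CC[SiH](CC)CC
Why: rhodium-catalysed 1,4-hydrosilylation of an enone with a trialkylsilane, which places hydrogen on the β-carbon and silicon on oxygen through the s-cis conformer, so the enol ether is fixed on the benzyl side with Z geometry while the aryl ketone, shielded by two ortho benzyloxy groups, should not compete.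

**Step 5**
Reactants: 7 the triethylsilyl enol ether ArCH2–CH=C(CH3)–OSiEt3; 8 dimethylmalonyl dichloride
Product: 10 2-[[3-acetyl-2,4-bis(benzyloxy)-6-methoxyphenyl]methyl]-3-hydroxy-4,4-dimethylcyclohex-2-ene-1,5-dione, via diketo acid chloride 9 (not isolated)
Conditions: 8 (1.1 equiv), ZnCl2 (0.2 equiv), CH2Cl2, −40 °C → rt until 7 is consumed, then 40 °C; dilute aqueous HCl work-up
Reagents that add atoms: none
Why: ZnCl2 activates one acyl chloride of 8 for a Mukaiyama-type C-acylation at the enol ether carbon that carries the ArCH2 group, chloride takes the silyl group, and the 2-acyl ketone 9 results with its second COCl intact; on warming, 9 enolises towards its methyl group and that carbon attacks the remaining COCl by addition–elimination with loss of HCl. The closest known reaction is the Effenberger cyclisation, the α,α'-diacylation of ketone enol ethers by malonyl dichlorides to cyclohexane-1,3,5-triones, joined here to the Lewis-acid-catalysed acylation of silyl enol ethers by acid chlorides. The single ring closes in a 6-(enolendo)-exo-trig mode. No stereocentre results, because the CH of 9 ends as an enol carbon and the Z geometry of 7 has no consequence. The step needs C- over O-acylation in the closure: 8 has no α-hydrogen, so no ketene path competes and the quaternary carbon arrives intact, the gem-dimethyl group holds the COCl close to the methyl enol, and an enol lactone from O-attack is an enol ester that HCl and ZnCl2 should reopen, whereas the trione is a stable vinylogous acid. Keeping the first acylation cold until 7 is consumed should prevent the HCl of the second stage from protonating the enol ether.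

**Step 6**
Reactants: 10 2-[[3-acetyl-2,4-bis(benzyloxy)-6-methoxyphenyl]methyl]-3-hydroxy-4,4-dimethylcyclohex-2-ene-1,5-dione
Product: 12 2-acetyl-6-[[3-acetyl-2,4-bis(benzyloxy)-6-methoxyphenyl]methyl]-3,5-dihydroxy-4,4-dimethylcyclohexa-2,5-dien-1-one, via enol acetate 11 (not isolated)
Conditions: AcCl (1.1 equiv), Et3N (2.5 equiv), CH2Cl2, 0 °C; then DMAP (0.2 equiv), rt → 35 °C; dilute aqueous HCl work-up
Reagents that add atoms: acetyl chloride, CC(Cl)=O
Why: O-acetylation of the vinylogous acid followed by DMAP-catalysed O-to-C acyl migration (the enol ester rearrangement used for 2-acylcyclohexane-1,3-diones), in which acyl transfer is reversible and should end at the ring CH2 between two carbonyls, the only carbon that gives an enolisable, hydrogen-bonded triketone, whichever enol acetate forms first.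

**Step 7**
Reactants: 12 2-acetyl-6-[[3-acetyl-2,4-bis(benzyloxy)-6-methoxyphenyl]methyl]-3,5-dihydroxy-4,4-dimethylcyclohexa-2,5-dien-1-one
Product: 13 2-acetyl-6-[(3-acetyl-2,4-dihydroxy-6-methoxyphenyl)methyl]-3,5-dihydroxy-4,4-dimethylcyclohexa-2,5-dien-1-one (CNP0224819.0)
Conditions: H2 (1 atm), Pd/C (10 wt %), EtOAc, rt
Reagents that add atoms: none
Why: hydrogenolysis of the two aryl benzyl ethers over Pd/C under neutral conditions, which should leave the chelated aryl ketone, the enolised triketone and the CH2 bridge between the rings untouched.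

**Compound list**
1 | 2,6-dihydroxy-4-methoxyacetophenone | COc1cc(O)c(C(C)=O)c(O)c1 | starting material
2 | [(3-acetyl-2,4-dihydroxy-6-methoxyphenyl)methylidene]dimethylammonium chloride (formed and hydrolysed in step 1) | COc1cc(O)c(C(C)=O)c(O)c1C=[N+](C)C.[Cl-] | intermediate
3 | 3-acetyl-2,4-dihydroxy-6-methoxybenzaldehyde | COc1cc(O)c(C(C)=O)c(O)c1C=O | intermediate
4 | 3-acetyl-2,4-bis(benzyloxy)-6-methoxybenzaldehyde | COc1cc(OCc2ccccc2)c(C(C)=O)c(OCc2ccccc2)c1C=O | intermediate
5 | 1-(triphenylphosphoranylidene)propan-2-one | CC(=O)C=P(c1ccccc1)(c1ccccc1)c1ccccc1 | starting material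
6 | (E)-4-[3-acetyl-2,4-bis(benzyloxy)-6-methoxyphenyl]but-3-en-2-one | COc1cc(OCc2ccccc2)c(C(C)=O)c(OCc2ccccc2)c1/C=C/C(C)=O | intermediate
7 | (Z)-1-[2,6-bis(benzyloxy)-4-methoxy-3-[3-(triethylsilyloxy)but-2-en-1-yl]phenyl]ethan-1-one | COc1cc(OCc2ccccc2)c(C(C)=O)c(OCc2ccccc2)c1C/C=C(/C)O[Si](CC)(CC)CC | intermediate
8 | dimethylmalonyl dichloride | CC(C)(C(=O)Cl)C(=O)Cl | starting material
9 | 4-[[3-acetyl-2,4-bis(benzyloxy)-6-methoxyphenyl]methyl]-2,2-dimethyl-3,5-dioxohexanoyl chloride (racemic, enolisable at C4; formed and consumed in step 5) | COc1cc(OCc2ccccc2)c(C(C)=O)c(OCc2ccccc2)c1CC(C(C)=O)C(=O)C(C)(C)C(=O)Cl | intermediate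
10 | 2-[[3-acetyl-2,4-bis(benzyloxy)-6-methoxyphenyl]methyl]-3-hydroxy-4,4-dimethylcyclohex-2-ene-1,5-dione | COc1cc(OCc2ccccc2)c(C(C)=O)c(OCc2ccccc2)c1CC1=C(O)C(C)(C)C(=O)CC1=O | intermediate
11 | 4-[[3-acetyl-2,4-bis(benzyloxy)-6-methoxyphenyl]methyl]-5-hydroxy-6,6-dimethyl-3-oxocyclohexa-1,4-dien-1-yl acetate (formed and consumed in step 6) | COc1cc(OCc2ccccc2)c(C(C)=O)c(OCc2ccccc2)c1CC1=C(O)C(C)(C)C(OC(C)=O)=CC1=O | intermediate
12 | 2-acetyl-6-[[3-acetyl-2,4-bis(benzyloxy)-6-methoxyphenyl]methyl]-3,5-dihydroxy-4,4-dimethylcyclohexa-2,5-dien-1-one | COc1cc(OCc2ccccc2)c(C(C)=O)c(OCc2ccccc2)c1CC1=C(O)C(C)(C)C(O)=C(C(C)=O)C1=O | intermediate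
13 | 2-acetyl-6-[(3-acetyl-2,4-dihydroxy-6-methoxyphenyl)methyl]-3,5-dihydroxy-4,4-dimethylcyclohexa-2,5-dien-1-one | COc1cc(O)c(C(C)=O)c(O)c1CC1=C(O)C(C)(C)C(O)=C(C(C)=O)C1=O | target

**Step count and risks**
Total step count: 7. Longest linear sequence: 7 steps, from 1 to 13.

Steps most likely to fail:

Step 5. The ring closure may run through the enol oxygen of 9 and stop at a six-membered enol lactone, or the HCl set free may cleave a benzyl ether next to the aryl ketone. The fallback sets out from 7 and forms the two ring bonds one at a time. ZnCl2-catalysed acylation of 7 with the catalogue half-ester chloride ethyl 3-chloro-2,2-dimethyl-3-oxopropanoate (CCOC(=O)C(C)(C)C(Cl)=O) in CH2Cl2 would give ethyl 4-[[3-acetyl-2,4-bis(benzyloxy)-6-methoxyphenyl]methyl]-2,2-dimethyl-3,5-dioxohexanoate F1. Since F1 has no second acyl chloride, it cannot lactonise. LiN(iPr)2 (3.5 equiv, which also covers the aryl methyl ketone) in THF at −78 → 0 °C would then generate the terminal carbanion of the diketone polyanion, which closes onto the ester in a Dieckmann-type Claisen condensation. Acidification returns the route to 10.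

Step 6. Acyl transfer may stall at the enol acetate, or a second acetylation on oxygen may consume the product. The fallback sets out from 10 and avoids acyl transfer altogether. Condensation with N,N-dimethylacetamide dimethyl acetal (CC(OC)(OC)N(C)C) in toluene at rt → 50 °C can only occur at the ring CH2, the one carbon able to carry an alkylidene. It would give the enaminone 2-[[3-acetyl-2,4-bis(benzyloxy)-6-methoxyphenyl]methyl]-6-[1-(dimethylamino)ethylidene]-3-hydroxy-4,4-dimethylcyclohex-2-ene-1,5-dione F2. Hydrolysis of this vinylogous amide with 2 M HCl in THF at 40 °C would release the acetyl group and return the route to 12.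

Step 4. Competing 1,2-hydrosilylation of the enone, slow reduction of the aryl ketone, or hydrolysis of the silyl enol ether during isolation may erode the material. The fallback sets out from 6 and replaces hydrosilylation by stoichiometric hydride conjugate addition. [(Ph3P)CuH]6 in benzene–THF at rt in the presence of Et3SiCl would deliver hydride to the β-carbon, and the copper enolate would be silylated on oxygen as it forms. This returns the route directly to 7 and makes no compound outside the list (F0).

**Further compounds**
F1 | step 5 | ethyl 4-[[3-acetyl-2,4-bis(benzyloxy)-6-methoxyphenyl]methyl]-2,2-dimethyl-3,5-dioxohexanoate (racemic, enolisable at C4) | COc1cc(OCc2ccccc2)c(C(C)=O)c(OCc2ccccc2)c1CC(C(C)=O)C(=O)C(C)(C)C(=O)OCC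
F2 | step 6 | 2-[[3-acetyl-2,4-bis(benzyloxy)-6-methoxyphenyl]methyl]-6-[1-(dimethylamino)ethylidene]-3-hydroxy-4,4-dimethylcyclohex-2-ene-1,5-dione (push-pull alkene, geometry not fixed) | COc1cc(OCc2ccccc2)c(C(C)=O)c(OCc2ccccc2)c1CC1=C(O)C(C)(C)C(=O)C(=C(C)N(C)C)C1=O
F0 | step 4 | none | none
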